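The plan cuts the C6–C7 bond of ring A, the benzenoid ring of the isocoumarin. C6 bears a free hydroxyl and sits between the unsubstituted carbons C5 and C7, so it can enter as a ketene carbon. A 2-pyranone (ring B) carrying a CH2CO2H arm at pyranone C4 and a 1-aryloxyvinyl group at pyranone C3 is dehydrated to a dienylketene; one six-electron electrocyclization then forms C6–C7, closes and aromatizes ring A and leaves the C6 oxygen as an acetate. The ether oxygen to ring C arrives as an aryl ester oxygen, and methylenation of that ester supplies the enol ether terminus C7.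

Key step: step 10

Remark: isocoumarin numbering is used (C1 lactone carbonyl, O2, C3 pentyl, C6 hydroxyl, C8 aryloxy); ring A is the benzene ring, ring B the lactone ring and ring C the pendant arene. The target has no stereocentre. The side-chain acid is carried through the methylenation as a triisopropylsilyl ester, because Cp2TiMe2 is destroyed by a free carboxylic acid.

Step 1
Reactants: 1 olivetol (5-pentylbenzene-1,3-diol)
Product: 2 1,3-dimethoxy-5-pentylbenzene
Conditions: MeI, K2CO3, acetone, reflux
Reagents that add atoms: iodomethane, CI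
Why: Williamson O-methylation of both phenols should cap the resorcinol as methyl ethers that later tolerate strong base, the titanium carbene and hot acetic anhydride.

Step 2
Reactants: 2 1,3-dimethoxy-5-pentylbenzene
Product: 4 2,4-dimethoxy-6-pentylbenzaldehyde, via aryl iminium chloride 3 (not isolated)
Conditions: POCl3, DMF, 0 °C to 80 °C; then H2O, 0 °C
Reagents that add atoms: N,N-dimethylformamide, CN(C)C=O; water, O; phosphoryl chloride, O=P(Cl)(Cl)Cl (counter-ion of 3 only)
Why: Vilsmeier–Haack formylation of 5-alkylresorcinol dimethyl ethers should go to the ring carbon para to one methoxy group and ortho to the alkyl chain in preference to the position between the two methoxy groups, which places the future phenol oxygen correctly.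

Step 3
Reactants: 4 2,4-dimethoxy-6-pentylbenzaldehyde
Product: 6 2,4-dimethoxy-6-pentylphenol, via aryl formate 5 (not isolated)
Conditions: mCPBA, CH2Cl2, 0 °C to rt; then K2CO3 (cat.), MeOH, rt
Reagents that add atoms: 3-chloroperoxybenzoic acid, OOC(=O)c1cccc(Cl)c1
Why: Baeyer–Villiger (Dakin-type) oxidation, in which the electron-rich aryl group migrates in preference to hydride, should give the formate, and mild methanolysis should release the phenol.

Step 4
Reactants: 7 hexanoyl chloride; 8 1-propynylmagnesium bromide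
Product: 10 non-2-yn-4-one, via 1-propynylzinc chloride 9 (not isolated)
Conditions: 8, ZnCl2, THF, 0 °C; then 7, Pd(PPh3)4 (2 mol %), 0 °C to rt
Reagents that add atoms: zinc chloride, Cl[Zn]Cl (zinc and chlorine of 9 only)
Why: Negishi-type acylation through the mild alkynylzinc reagent should stop at the ketone and avoid the double addition expected from the Grignard reagent itself.

Step 5
Reactants: 10 non-2-yn-4-one; 11 tert-butyl ethyl malonate
Product: 13 tert-butyl 4-methyl-2-oxo-6-pentyl-2H-pyran-3-carboxylate, via Michael adduct 12 (not isolated)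
Conditions: NaOEt (0.3 equiv), EtOH, 0 °C to 60 °C
Reagents that add atoms: none
Why: Conjugate addition of the malonate anion to C2 of the ynone and lactonization of the dienolate oxygen onto the ethyl ester (ethoxide leaves far more easily than tert-butoxide from the hindered ester) should give the 2-pyranone, the classical malonate–alkynyl ketone pyranone annulation.

Step 6
Reactants: 13 tert-butyl 4-methyl-2-oxo-6-pentyl-2H-pyran-3-carboxylate
Product: 14 4-methyl-2-oxo-6-pentyl-2H-pyran-3-carboxylic acid
Conditions: TFA, CH2Cl2, rt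
Reagents that add atoms: none
Why: Acidolysis of the tert-butyl ester with loss of 2-methylpropene should free the acid without the aqueous base that would open the pyranone.

Step 7
Reactants: 14 4-methyl-2-oxo-6-pentyl-2H-pyran-3-carboxylic acid; 6 2,4-dimethoxy-6-pentylphenol
Product: 16 2,4-dimethoxy-6-pentylphenyl 4-methyl-2-oxo-6-pentyl-2H-pyran-3-carboxylate, via acid chloride 15 (not isolated)
Conditions: (COCl)2, DMF (cat.), CH2Cl2, 0 °C to rt; evaporate; then 6, pyridine, DMAP (cat.), CH2Cl2, 0 °C to rt
Reagents that add atoms: oxalyl chloride, O=C(Cl)C(Cl)=O (chlorine of 15 only)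
Why: Acyl chloride formation followed by DMAP-catalysed acylation of the hindered phenol (nucleophilic acyl substitution) should give the aryl ester, pyridine being too weak a base to deprotonate the 4-methyl group.

Step 8
Reactants: 16 2,4-dimethoxy-6-pentylphenyl 4-methyl-2-oxo-6-pentyl-2H-pyran-3-carboxylate
Product: 19 tri(propan-2-yl)silyl 2-{3-[(2,4-dimethoxy-6-pentylphenoxy)carbonyl]-2-oxo-6-pentyl-2H-pyran-4-yl}acetate, via lithium dienolate 17 (not isolated), via lithium carboxylate 18 (not isolated)
Conditions: LiN(iPr)2 (1.1 equiv), THF, −78 °C; CO2 (gas), −78 °C; then iPr3SiOTf, −78 °C to 0 °C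
Reagents that add atoms: carbon dioxide, O=C=O; triisopropylsilyl trifluoromethanesulfonate, CC(C)[Si](OS(=O)(=O)C(F)(F)F)(C(C)C)C(C)C; lithium diisopropylamide, [Li+].CC(C)[N-]C(C)C (lithium of 17 and 18 only)
Why: Lateral (vinylogous) lithiation of the 4-methyl group, which lies syn to the coordinating ester carbonyl and gives an anion delocalized into both carbonyl groups as in the lateral lithiation of ortho-toluates, followed by carboxylation at the terminal carbon and O-silylation, should install the acetic acid arm in a form that carries no acidic proton into the methylenation.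

Step 9
Reactants: 19 tri(propan-2-yl)silyl 2-{3-[(2,4-dimethoxy-6-pentylphenoxy)carbonyl]-2-oxo-6-pentyl-2H-pyran-4-yl}acetate
Product: 21 2-{3-[1-(2,4-dimethoxy-6-pentylphenoxy)ethenyl]-2-oxo-6-pentyl-2H-pyran-4-yl}acetic acid, via silyl ester enol ether 20 (not isolated)
Conditions: Cp2TiMe2 (3 equiv), toluene, 70 °C, dark; filter through Celite, evaporate; then Bu4NF, AcOH, THF, 0 °C
Reagents that add atoms: bis(cyclopentadienyl)dimethyltitanium (Cp2TiMe2), C[Ti](C)(C1C=CC=C1)C1C=CC=C1
Why: Petasis methylenation, in which Cp2Ti=CH2 formed on heating adds [2+2] to a carbonyl group and cycloreverts, should convert the aryl ester into the 1-aryloxyvinyl group because the silyl ester is shielded by its triisopropylsilyl group and the ring B lactone carbonyl is deactivated by conjugation with the ring oxygen and the diene, and buffered fluoride then removes the silyl ester without acid that would hydrolyse the enol ether.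

Step 10
Reactants: 21 2-{3-[1-(2,4-dimethoxy-6-pentylphenoxy)ethenyl]-2-oxo-6-pentyl-2H-pyran-4-yl}acetic acid
Product: 26 8-(2,4-dimethoxy-6-pentylphenoxy)-1-oxo-3-pentyl-1H-isochromen-6-yl acetate, via mixed anhydride 22 (not isolated), via dienylketene 23 (not isolated), via cyclohexadienone 24 (not isolated), via phenol 25 (not isolated)
Conditions: Ac2O, NaOAc, 110 °C
Reagents that add atoms: acetic anhydride, CC(=O)OC(C)=O
Why: Acyl exchange gives mixed anhydride 22, whose methylene (future C5) is acidified by the carbonyl group and the pyranone, so E1cB loss of acetate gives dienylketene 23, in which the ketene bond C6=C5, the ring B bond C4a=C8a and the enol ether bond C8=C7 make up a hexatriene. Thermal disrotatory six-electron electrocyclization joins C6 to C7 to give dienone 24, which enolizes to phenol 25 and is acetylated in the same flask. The closest known reaction is the Ac2O/NaOAc benzannulation of 3,5-dienoic acids (Stobbe half-esters to 1-naphthyl acetates), here with a pyranone double bond as the central alkene and an aryl enol ether as the terminus; direct acylation of the nucleophilic carbon C7 by 22 would give the same product. Ring A closes as a six-membered carbocycle in the electrocyclic mode, and this is the only closure available because the endocyclic C4a=C8a bond holds the two arms cis while the lactone carbonyl oxygen is locked anti to the ketene. No stereocentre is formed. The step needs cyclization to outrun capture or dimerization of the ketene and the acid-labile enol ether to survive, which the pre-organized triene and the acetate buffer should secure.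

Step 11
Reactants: 26 8-(2,4-dimethoxy-6-pentylphenoxy)-1-oxo-3-pentyl-1H-isochromen-6-yl acetate
Product: 28 8-(2,4-dihydroxy-6-pentylphenoxy)-6-hydroxy-3-pentyl-1H-isochromen-1-one, via diphenol acetate 27 (not isolated)
Conditions: BBr3 (6 equiv), CH2Cl2, −78 °C to rt; then MeOH, 0 °C to rt
Reagents that add atoms: none
Why: Lewis-acid ether cleavage, in which bromide attacks the methyl group of each boron-complexed aryl methyl ether, should spare the diaryl ether and the enol lactone because neither offers an sp3 carbon to bromide, and HBr-catalysed methanolysis of the aryl acetate during the quench should release the third phenol.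

Compound list

1 | olivetol (5-pentylbenzene-1,3-diol) | CCCCCc1cc(O)cc(O)c1 | starting material
2 | 1,3-dimethoxy-5-pentylbenzene | CCCCCc1cc(OC)cc(OC)c1 | intermediate
3 | [(2,4-dimethoxy-6-pentylphenyl)methylidene]dimethylazanium chloride | CCCCCc1cc(OC)cc(OC)c1C=[N+](C)C.[Cl-] | intermediate (not isolated)
4 | 2,4-dimethoxy-6-pentylbenzaldehyde | CCCCCc1cc(OC)cc(OC)c1C=O | intermediate
5 | 2,4-dimethoxy-6-pentylphenyl formate | CCCCCc1cc(OC)cc(OC)c1OC=O | intermediate (not isolated)
6 | 2,4-dimethoxy-6-pentylphenol | CCCCCc1cc(OC)cc(OC)c1O | intermediate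
7 | hexanoyl chloride | CCCCCC(Cl)=O | starting material
8 | 1-propynylmagnesium bromide | CC#C[Mg]Br | starting material
9 | 1-propynylzinc chloride | CC#C[Zn]Cl | intermediate (not isolated)
10 | non-2-yn-4-one | CCCCCC(=O)C#CC | intermediate
11 | tert-butyl ethyl malonate (tert-butyl ethyl propanedioate) | CCOC(=O)CC(=O)OC(C)(C)C | starting material
12 | tert-butyl ethyl 2-[(2Z)-4-oxonon-2-en-2-yl]propanedioate (racemic at the malonate carbon) | CCCCCC(=O)/C=C(/C)C(C(=O)OCC)C(=O)OC(C)(C)C | intermediate (not isolated)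
13 | tert-butyl 4-methyl-2-oxo-6-pentyl-2H-pyran-3-carboxylate | CCCCCc1cc(C)c(C(=O)OC(C)(C)C)c(=O)o1 | intermediate
14 | 4-methyl-2-oxo-6-pentyl-2H-pyran-3-carboxylic acid | CCCCCc1cc(C)c(C(=O)O)c(=O)o1 | intermediate
15 | 4-methyl-2-oxo-6-pentyl-2H-pyran-3-carbonyl chloride | CCCCCc1cc(C)c(C(Cl)=O)c(=O)o1 | intermediate (not isolated)
16 | 2,4-dimethoxy-6-pentylphenyl 4-methyl-2-oxo-6-pentyl-2H-pyran-3-carboxylate | CCCCCc1cc(C)c(C(=O)Oc2c(OC)cc(OC)cc2CCCCC)c(=O)o1 | intermediate
17 | lithium (2,4-dimethoxy-6-pentylphenoxy)(4-methylidene-2-oxo-6-pentyl-2H-pyran-3(4H)-ylidene)methanolate (enolate geometry not defined) | [Li+].[O-]C(Oc1c(OC)cc(OC)cc1CCCCC)=C1C(=C)C=C(CCCCC)OC1=O | intermediate (not isolated)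
18 | lithium 2-{3-[(2,4-dimethoxy-6-pentylphenoxy)carbonyl]-2-oxo-6-pentyl-2H-pyran-4-yl}acetate | [Li+].[O-]C(=O)Cc1cc(CCCCC)oc(=O)c1C(=O)Oc1c(OC)cc(OC)cc1CCCCC | intermediate (not isolated)
19 | tri(propan-2-yl)silyl 2-{3-[(2,4-dimethoxy-6-pentylphenoxy)carbonyl]-2-oxo-6-pentyl-2H-pyran-4-yl}acetate | CC(C)[Si](OC(=O)Cc1cc(CCCCC)oc(=O)c1C(=O)Oc1c(OC)cc(OC)cc1CCCCC)(C(C)C)C(C)C | intermediate
20 | tri(propan-2-yl)silyl 2-{3-[1-(2,4-dimethoxy-6-pentylphenoxy)ethenyl]-2-oxo-6-pentyl-2H-pyran-4-yl}acetate | CC(C)[Si](OC(=O)Cc1cc(CCCCC)oc(=O)c1C(=C)Oc1c(OC)cc(OC)cc1CCCCC)(C(C)C)C(C)C | intermediate (not isolated)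
21 | 2-{3-[1-(2,4-dimethoxy-6-pentylphenoxy)ethenyl]-2-oxo-6-pentyl-2H-pyran-4-yl}acetic acid | C=C(Oc1c(OC)cc(OC)cc1CCCCC)c1c(CC(=O)O)cc(CCCCC)oc1=O | intermediate
22 | acetic 2-{3-[1-(2,4-dimethoxy-6-pentylphenoxy)ethenyl]-2-oxo-6-pentyl-2H-pyran-4-yl}acetic anhydride | C=C(Oc1c(OC)cc(OC)cc1CCCCC)c1c(CC(=O)OC(C)=O)cc(CCCCC)oc1=O | intermediate (not isolated)
23 | 3-[1-(2,4-dimethoxy-6-pentylphenoxy)ethenyl]-4-(2-oxoethenyl)-6-pentyl-2H-pyran-2-one | C=C(Oc1c(OC)cc(OC)cc1CCCCC)c1c(C=C=O)cc(CCCCC)oc1=O | intermediate (not isolated)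
24 | 8-(2,4-dimethoxy-6-pentylphenoxy)-3-pentyl-1H-isochromene-1,6(7H)-dione | CCCCCC1=CC2=CC(=O)CC(Oc3c(OC)cc(OC)cc3CCCCC)=C2C(=O)O1 | intermediate (not isolated)
25 | 8-(2,4-dimethoxy-6-pentylphenoxy)-6-hydroxy-3-pentyl-1H-isochromen-1-one | CCCCCc1cc2cc(O)cc(Oc3c(OC)cc(OC)cc3CCCCC)c2c(=O)o1 | intermediate (not isolated)
26 | 8-(2,4-dimethoxy-6-pentylphenoxy)-1-oxo-3-pentyl-1H-isochromen-6-yl acetate | CCCCCc1cc2cc(OC(C)=O)cc(Oc3c(OC)cc(OC)cc3CCCCC)c2c(=O)o1 | intermediate
27 | 8-(2,4-dihydroxy-6-pentylphenoxy)-1-oxo-3-pentyl-1H-isochromen-6-yl acetate | CCCCCc1cc2cc(OC(C)=O)cc(Oc3c(O)cc(O)cc3CCCCC)c2c(=O)o1 | intermediate (not isolated)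
28 | 8-(2,4-dihydroxy-6-pentylphenoxy)-6-hydroxy-3-pentyl-1H-isochromen-1-one (CNP0213708.0) | CCCCCc1cc2cc(O)cc(Oc3c(O)cc(O)cc3CCCCC)c2c(=O)o1 | target

Total step count: 11.
Longest linear sequence: 8 steps (steps 4 to 11 from 7 and 8; equally steps 1 to 3 and 7 to 11 from 1).

Steps most likely to fail

Step 9. Cp2Ti=CH2 may fail to discriminate between the hindered aryl ester and the silyl ester, or conversion may be so slow that the reagent decays first, so that over-methylenated or unchanged material results. The fallback removes the second ester from the methylenation by reversing the order of steps 8 and 9. It sets out from 16, which is heated with Cp2TiMe2 in toluene at 70 °C before the side chain exists, to give 3-[1-(2,4-dimethoxy-6-pentylphenoxy)ethenyl]-4-methyl-6-pentyl-2H-pyran-2-one F1. F1 is deprotonated at the 4-methyl group with LiN(iPr)2 in THF at −78 °C and quenched with CO2, with a pH 5 work-up, and the route is rejoined at 21. No silyl ester is needed. The cost is that the ester director is gone, so the site of deprotonation (4-methyl against C1′ of the pentyl chain) would have to be confirmed.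

Step 10. The ketene may be intercepted by acetate or acetic acid, the enol ether may be protonated in the hot medium, or decarboxylation of the pyranone acetic acid may outrun anhydride formation. The fallback replaces the thermal ketene route by a cold ionic ring closure. It sets out from 21, which with 1-chloro-N,N,2-trimethylprop-1-en-1-amine in CH2Cl2 at 0 °C gives, under neutral conditions, 2-{3-[1-(2,4-dimethoxy-6-pentylphenoxy)ethenyl]-2-oxo-6-pentyl-2H-pyran-4-yl}acetyl chloride F2. AgOTf with 2,6-di-tert-butyl-4-methylpyridine at −40 °C should then close ring A by Friedel–Crafts-type acylation of the enol ether carbon C7, and the aryloxy-stabilized cation loses a proton to give the phenol. The route is rejoined at 25, now isolated, which is taken through the conditions of step 11 to 28.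

Step 8. Deprotonation may take place at C1′ of the 6-pentyl chain instead of the 4-methyl group, or the dienolate may add to a second pyranone, so that regioisomeric or dimeric acids form. The fallback builds the two-carbon arm into the alkyne, so that no lateral metalation is needed.
- It sets out from 7, which is coupled (n-BuLi, ZnCl2, then Pd(PPh3)4) with purchased tert-butyl(but-3-yn-1-yloxy)diphenylsilane, C#CCCO[Si](c1ccccc1)(c1ccccc1)C(C)(C)C, to give 1-{[tert-butyl(diphenyl)silyl]oxy}dec-3-yn-5-one F3.
- Annulation with 11 (NaOEt, EtOH) gives tert-butyl 4-(2-{[tert-butyl(diphenyl)silyl]oxy}ethyl)-2-oxo-6-pentyl-2H-pyran-3-carboxylate F4.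
- TFA gives 4-(2-{[tert-butyl(diphenyl)silyl]oxy}ethyl)-2-oxo-6-pentyl-2H-pyran-3-carboxylic acid F5.
- Esterification with 6 under the conditions of step 7 gives 2,4-dimethoxy-6-pentylphenyl 4-(2-{[tert-butyl(diphenyl)silyl]oxy}ethyl)-2-oxo-6-pentyl-2H-pyran-3-carboxylate F6.
- Cp2TiMe2, with only one ester present, gives 4-(2-{[tert-butyl(diphenyl)silyl]oxy}ethyl)-3-[1-(2,4-dimethoxy-6-pentylphenoxy)ethenyl]-6-pentyl-2H-pyran-2-one F7.
- Bu4NF buffered with AcOH gives 3-[1-(2,4-dimethoxy-6-pentylphenoxy)ethenyl]-4-(2-hydroxyethyl)-6-pentyl-2H-pyran-2-one F8.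
- TEMPO with PhI(OAc)2 in MeCN–H2O oxidizes the primary alcohol to the acid, and the route is rejoined at 21.

Further compounds

F1 | step 9 | 3-[1-(2,4-dimethoxy-6-pentylphenoxy)ethenyl]-4-methyl-6-pentyl-2H-pyran-2-one | C=C(Oc1c(OC)cc(OC)cc1CCCCC)c1c(C)cc(CCCCC)oc1=O
F2 | step 10 | 2-{3-[1-(2,4-dimethoxy-6-pentylphenoxy)ethenyl]-2-oxo-6-pentyl-2H-pyran-4-yl}acetyl chloride | C=C(Oc1c(OC)cc(OC)cc1CCCCC)c1c(CC(Cl)=O)cc(CCCCC)oc1=O
F3 | step 8 | 1-{[tert-butyl(diphenyl)silyl]oxy}dec-3-yn-5-one | CCCCCC(=O)C#CCCO[Si](c1ccccc1)(c1ccccc1)C(C)(C)C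
F4 | step 8 | tert-butyl 4-(2-{[tert-butyl(diphenyl)silyl]oxy}ethyl)-2-oxo-6-pentyl-2H-pyran-3-carboxylate | CCCCCc1cc(CCO[Si](c2ccccc2)(c2ccccc2)C(C)(C)C)c(C(=O)OC(C)(C)C)c(=O)o1
F5 | step 8 | 4-(2-{[tert-butyl(diphenyl)silyl]oxy}ethyl)-2-oxo-6-pentyl-2H-pyran-3-carboxylic acid | CCCCCc1cc(CCO[Si](c2ccccc2)(c2ccccc2)C(C)(C)C)c(C(=O)O)c(=O)o1
F6 | step 8 | 2,4-dimethoxy-6-pentylphenyl 4-(2-{[tert-butyl(diphenyl)silyl]oxy}ethyl)-2-oxo-6-pentyl-2H-pyran-3-carboxylate | CCCCCc1cc(CCO[Si](c2ccccc2)(c2ccccc2)C(C)(C)C)c(C(=O)Oc2c(OC)cc(OC)cc2CCCCC)c(=O)o1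
F7 | step 8 | 4-(2-{[tert-butyl(diphenyl)silyl]oxy}ethyl)-3-[1-(2,4-dimethoxy-6-pentylphenoxy)ethenyl]-6-pentyl-2H-pyran-2-one | C=C(Oc1c(OC)cc(OC)cc1CCCCC)c1c(CCO[Si](c2ccccc2)(c2ccccc2)C(C)(C)C)cc(CCCCC)oc1=O
F8 | step 8 | 3-[1-(2,4-dimethoxy-6-pentylphenoxy)ethenyl]-4-(2-hydroxyethyl)-6-pentyl-2H-pyran-2-one | C=C(Oc1c(OC)cc(OC)cc1CCCCC)c1c(CCO)cc(CCCCC)oc1=O
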